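Everything rests on cutting both flavan units at C4–C4a. In each unit a C4 methylene is bonded to C4a of a symmetric 5,7-dioxygenated ring A and sits beside an R-configured C3 carbinol, the imprint of an aryl ether opening a terminal epoxide. One gold-catalysed operation therefore forms both C4–C4a bonds and closes both pyran rings. Its precursor is a benzyl-protected benzotropolone whose C2 and C8 each carry a 1-[3,5-bis(benzyloxy)phenoxy]-2,3-epoxypropyl arm with all four stereocentres in place. The core comes from a carbonyl ylide cycloaddition and ring opening; each arm from vinyl addition, tartrate-controlled epoxidation and O-arylation with retention (arm F) or inversion (arm G).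

Key step: step 23

Remark: core atoms are numbered as in benzo[7]annulen-5-one throughout (arm or unit F on C2, arm or unit G on C8); 25, 32 and 36 are taken as purchasable, 32 being otherwise the twofold O-benzylation product of phloroglucinol.
Remark: the stereodescriptors of the key-step substrate 33 and product 34 were re-derived atom by atom and agree with the target (unit F 2S,3R, unit G 2R,3R), so both structures are used without correction.
Remark: the two arm carbons are kept different from the start (C2 as acetal, C8 as ester and then silyl ether), and the ester is reduced on the oxabicycle, because a tropone would compete for hydride.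

Step 1
Reactants: 1 5-bromo-2-hydroxy-3-methoxybenzaldehyde
Product: 2 2-(benzyloxy)-5-bromo-3-methoxybenzaldehyde
Conditions: BnBr, K2CO3, DMF, rt
Reagents that add atoms: benzyl bromide BrCc1ccccc1
Why: Williamson ether synthesis on the phenoxide protects the future C3 oxygen as a hydrogenolysable benzyl ether, while the methyl ether is kept because it will flank the lithiation site of step 3 and the carbenoid of step 8, where a benzyl group could migrate.

Step 2
Reactants: 2 2-(benzyloxy)-5-bromo-3-methoxybenzaldehyde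
Product: 3 2-[2-(benzyloxy)-5-bromo-3-methoxyphenyl]-1,3-dioxolane
Conditions: HOCH2CH2OH, TsOH (cat.), toluene, reflux, azeotropic removal of water
Reagents that add atoms: ethylene glycol OCCO
Why: Acid-catalysed acetalisation masks the aldehyde, the future arm F carbon, against the organolithium, carbenoid and hydride steps.

Step 3
Reactants: 3 2-[2-(benzyloxy)-5-bromo-3-methoxyphenyl]-1,3-dioxolane
Product: 5 3-(benzyloxy)-6-bromo-4-(1,3-dioxolan-2-yl)-2-methoxybenzoic acid, via aryllithium 4 (not isolated)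
Conditions: LiN(iPr)2, THF, −78 °C; CO2; aq. HCl to pH 4, 0 °C
Reagents that add atoms: carbon dioxide O=C=O
Why: Directed ortho-metalation with the amide base removes the most acidic ring proton, the one flanked by OMe and Br, and carboxylation of aryllithium 4 at −78 °C is faster than aryne formation.

Step 4
Reactants: 5 3-(benzyloxy)-6-bromo-4-(1,3-dioxolan-2-yl)-2-methoxybenzoic acid
Product: 9 3-(benzyloxy)-6-{[(tert-butyldimethylsilyl)oxy]methyl}-4-(1,3-dioxolan-2-yl)-2-methoxybenzoic acid, via C-lithio carboxylate 6 (not isolated), via dilithium alkoxide carboxylate 7 (not isolated), via bis-silyl derivative 8 (not isolated)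
Conditions: n-BuLi (2.1 equiv), THF, −78 °C; CH2O (g), −78 → 0 °C; TBSCl, imidazole, DMF, rt; K2CO3, MeOH/H2O; pH 5
Reagents that add atoms: formaldehyde C=O; tert-butyl(chloro)dimethylsilane CC(C)(C)[Si](C)(C)Cl
Why: Bromine–lithium exchange on the lithium carboxylate (Parham-type), hydroxymethylation by formaldehyde and O-silylation are run in one flask so that the hydroxy acid never meets acid and cannot lactonise, and the labile silyl ester of 8 is cleaved selectively by aqueous carbonate.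

Step 5
Reactants: 9 3-(benzyloxy)-6-{[(tert-butyldimethylsilyl)oxy]methyl}-4-(1,3-dioxolan-2-yl)-2-methoxybenzoic acid
Product: 11 1-[3-(benzyloxy)-6-{[(tert-butyldimethylsilyl)oxy]methyl}-4-(1,3-dioxolan-2-yl)-2-methoxyphenyl]-2-diazoethan-1-one, via acid chloride 10 (not isolated)
Conditions: Me2C=C(Cl)NMe2, CH2Cl2, 0 °C → rt; CH2N2 (3 equiv), Et2O, 0 °C
Reagents that add atoms: diazomethane C=[N+]=[N-]
Why: The chloroenamine forms the acid chloride under neutral conditions that spare acetal and silyl ether, and acylation of diazomethane (diazoketone synthesis of the Arndt–Eistert type, a second equivalent scavenging HCl) gives 11.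

Step 6
Reactants: 11 1-[3-(benzyloxy)-6-{[(tert-butyldimethylsilyl)oxy]methyl}-4-(1,3-dioxolan-2-yl)-2-methoxyphenyl]-2-diazoethan-1-one
Product: 12 1-[3-(benzyloxy)-4-(1,3-dioxolan-2-yl)-6-(hydroxymethyl)-2-methoxyphenyl]-2-diazoethan-1-one
Conditions: Bu4NF, AcOH, THF, 0 °C
Reagents that add atoms: none
Why: Fluoride-mediated desilylation, buffered with AcOH, frees the benzylic alcohol without harming the diazoketone.

Step 7
Reactants: 12 1-[3-(benzyloxy)-4-(1,3-dioxolan-2-yl)-6-(hydroxymethyl)-2-methoxyphenyl]-2-diazoethan-1-one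
Product: 13 4-(benzyloxy)-2-(diazoacetyl)-5-(1,3-dioxolan-2-yl)-3-methoxybenzaldehyde
Conditions: MnO2, CH2Cl2, rt
Reagents that add atoms: none
Why: MnO2 oxidation of the benzylic alcohol is neutral and tolerated by diazo compounds, and the aldehyde is made last and used at once because base would let the diazo carbon add to it.

Step 8
Reactants: 13 4-(benzyloxy)-2-(diazoacetyl)-5-(1,3-dioxolan-2-yl)-3-methoxybenzaldehyde; 14 methyl propiolate
Product: 16 methyl 3-(benzyloxy)-2-(1,3-dioxolan-2-yl)-4-methoxy-5-oxo-6,9-dihydro-5H-6,9-epoxybenzo[7]annulene-8-carboxylate (racemic), via carbonyl ylide 15 (not isolated)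
Conditions: Rh2(OAc)4 (2 mol %), 14 (5 equiv), CH2Cl2, rt, slow addition of 13
Reagents that add atoms: none
Why: Rhodium carbenoid formation and capture by the ortho aldehyde oxygen give the 2-benzopyrylium-4-olate 15, whose 1,3-dipolar cycloaddition to the alkyne is controlled by the dipole HOMO so that the enolate-type carbon bonds to the unsubstituted alkyne carbon and the ester lands on C8, while the oxygen bridge fixes the relative configuration of the two new bridgehead centres (racemate), both of which are erased in step 12.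

Step 9
Reactants: 16 methyl 3-(benzyloxy)-2-(1,3-dioxolan-2-yl)-4-methoxy-5-oxo-6,9-dihydro-5H-6,9-epoxybenzo[7]annulene-8-carboxylate
Product: 17 [3-(benzyloxy)-2-(1,3-dioxolan-2-yl)-5-hydroxy-4-methoxy-6,9-dihydro-5H-6,9-epoxybenzo[7]annulen-8-yl]methanol (racemic mixture of C5 epimers)
Conditions: i-Bu2AlH (4.5 equiv), CH2Cl2, −78 °C; aq. potassium sodium tartrate
Reagents that add atoms: none
Why: Hydride reduction with i-Bu2AlH takes the enoate to the allylic alcohol (1,2-reduction) and the ketone to the carbinol on the bicycle, before a hydride-sensitive tropone exists, and the C5 epimer mixture is irrelevant because step 11 reoxidises that centre.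

Step 10
Reactants: 17 [3-(benzyloxy)-2-(1,3-dioxolan-2-yl)-5-hydroxy-4-methoxy-6,9-dihydro-5H-6,9-epoxybenzo[7]annulen-8-yl]methanol
Product: 18 3-(benzyloxy)-8-{[(tert-butyldiphenylsilyl)oxy]methyl}-2-(1,3-dioxolan-2-yl)-4-methoxy-6,9-dihydro-5H-6,9-epoxybenzo[7]annulen-5-ol
Conditions: TBDPSCl, imidazole, CH2Cl2, 0 °C
Reagents that add atoms: tert-butyl(chloro)diphenylsilane CC(C)(C)[Si](Cl)(c1ccccc1)c1ccccc1
Why: Steric selectivity of silylation puts the bulky silyl group on the primary allylic alcohol and leaves the hindered secondary benzylic alcohol, which masks the future arm G carbon at the alcohol level.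

Step 11
Reactants: 18 3-(benzyloxy)-8-{[(tert-butyldiphenylsilyl)oxy]methyl}-2-(1,3-dioxolan-2-yl)-4-methoxy-6,9-dihydro-5H-6,9-epoxybenzo[7]annulen-5-ol
Product: 19 3-(benzyloxy)-8-{[(tert-butyldiphenylsilyl)oxy]methyl}-2-(1,3-dioxolan-2-yl)-4-methoxy-6,9-dihydro-5H-6,9-epoxybenzo[7]annulen-5-one
Conditions: Dess–Martin periodinane, NaHCO3, CH2Cl2, rt
Reagents that add atoms: none
Why: Dess–Martin oxidation restores the aryl ketone required for tropolone formation under buffered, non-acidic conditions.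

Step 12
Reactants: 19 3-(benzyloxy)-8-{[(tert-butyldiphenylsilyl)oxy]methyl}-2-(1,3-dioxolan-2-yl)-4-methoxy-6,9-dihydro-5H-6,9-epoxybenzo[7]annulen-5-one
Product: 20 8-{[(tert-butyldiphenylsilyl)oxy]methyl}-3,4,6-trihydroxy-5-oxo-5H-benzo[7]annulene-2-carbaldehyde
Conditions: BCl3, C6HMe5, CH2Cl2, −78 → −30 °C; aq. NaHCO3, THF
Reagents that add atoms: water O
Why: Lewis-acid ring opening of the oxabicycle (ionisation of the bridging C9–O bond to a benzylic allylic cation, then loss of H6) gives the tropolone, while the same BCl3 cleaves the aryl benzyl ether (cation trapped by C6HMe5) and the peri methyl ether (chelation to C5=O) and the dioxolane is hydrolysed on work-up, the bulky silyl ether being stable at low temperature.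

Step 13
Reactants: 20 8-{[(tert-butyldiphenylsilyl)oxy]methyl}-3,4,6-trihydroxy-5-oxo-5H-benzo[7]annulene-2-carbaldehyde
Product: 21 3,4,6-tris(benzyloxy)-8-{[(tert-butyldiphenylsilyl)oxy]methyl}-5-oxo-5H-benzo[7]annulene-2-carbaldehyde
Conditions: BnBr (3.6 equiv), K2CO3, DMF, rt → 50 °C
Reagents that add atoms: benzyl bromide BrCc1ccccc1
Why: Williamson benzylation of the two phenols and the tropolone installs the hydrogenolysable protecting groups, with the tropolonate expected to react at O6 because O5 is shielded by the C4 substituent.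

Step 14
Reactants: 21 3,4,6-tris(benzyloxy)-8-{[(tert-butyldiphenylsilyl)oxy]methyl}-5-oxo-5H-benzo[7]annulene-2-carbaldehyde; 22 vinylmagnesium bromide
Product: 23 3,4,6-tris(benzyloxy)-8-{[(tert-butyldiphenylsilyl)oxy]methyl}-2-(1-hydroxyprop-2-en-1-yl)-5H-benzo[7]annulen-5-one (racemic)
Conditions: 22 (1.2 equiv), THF, −78 °C; aq. NH4Cl
Reagents that add atoms: none
Why: Grignard 1,2-addition to the aldehyde, helped by chelation to the ortho benzyloxy group, is much faster at −78 °C than attack on the hindered tropone carbonyl, and it gives a racemic carbinol that step 15 resolves.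

Step 15
Reactants: 23 3,4,6-tris(benzyloxy)-8-{[(tert-butyldiphenylsilyl)oxy]methyl}-2-(1-hydroxyprop-2-en-1-yl)-5H-benzo[7]annulen-5-one
Product: 24 3,4,6-tris(benzyloxy)-8-{[(tert-butyldiphenylsilyl)oxy]methyl}-2-{(S)-hydroxy[(2R)-oxiran-2-yl]methyl}-5H-benzo[7]annulen-5-one
Conditions: Ti(OiPr)4 (30 mol %), L-(+)-DIPT (36 mol %), t-BuOOH (0.55 equiv), 4 Å MS, CH2Cl2, −20 °C
Reagents that add atoms: tert-butyl hydroperoxide CC(C)(C)OO
Why: Sharpless kinetic resolution, in which with L-(+)-tartrate only the (R)-carbinol enantiomer (OH > aryl > vinyl) is epoxidised rapidly, on the face that gives the erythro epoxy alcohol with (S)-carbinol (priority change) and (R)-oxirane centres, which become C2 and C3 of unit F, while the slow enantiomer is removed as unreacted allylic alcohol.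

Step 16
Reactants: 25 3,5-bis(benzyloxy)phenylboronic acid
Product: 26 potassium [3,5-bis(benzyloxy)phenyl]trifluoroborate
Conditions: KHF2, MeOH/H2O, rt
Reagents that add atoms: potassium hydrogen difluoride [K+].[F-].F
Why: Fluoride exchange on boron with KHF2 is the standard preparation of an air-stable potassium aryltrifluoroborate.

Step 17
Reactants: 24 3,4,6-tris(benzyloxy)-8-{[(tert-butyldiphenylsilyl)oxy]methyl}-2-{(S)-hydroxy[(2R)-oxiran-2-yl]methyl}-5H-benzo[7]annulen-5-one; 26 potassium [3,5-bis(benzyloxy)phenyl]trifluoroborate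
Product: 27 2-{(S)-[3,5-bis(benzyloxy)phenoxy][(2R)-oxiran-2-yl]methyl}-3,4,6-tris(benzyloxy)-8-{[(tert-butyldiphenylsilyl)oxy]methyl}-5H-benzo[7]annulen-5-one
Conditions: 26 (2.5 equiv), Cu(OAc)2·H2O (20 mol %), DMAP (40 mol %), 4 Å MS, O2 (1 atm), CH2Cl2, rt
Reagents that add atoms: none
Why: Chan–Lam oxidative coupling forms the aryl–oxygen bond at copper from the alcohol oxygen, so the carbinol C–O bond is never broken (retention, 2S of unit F), and the near-neutral conditions avoid the alkoxide that would trigger Payne rearrangement.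

Step 18
Reactants: 27 2-{(S)-[3,5-bis(benzyloxy)phenoxy][(2R)-oxiran-2-yl]methyl}-3,4,6-tris(benzyloxy)-8-{[(tert-butyldiphenylsilyl)oxy]methyl}-5H-benzo[7]annulen-5-one
Product: 28 2-{(S)-[3,5-bis(benzyloxy)phenoxy][(2R)-oxiran-2-yl]methyl}-3,4,6-tris(benzyloxy)-8-(hydroxymethyl)-5H-benzo[7]annulen-5-one
Conditions: Bu4NF, AcOH, THF, 0 °C → rt
Reagents that add atoms: none
Why: Fluoride-mediated desilylation buffered with AcOH frees the primary alcohol and leaves the epoxide, the aryl ethers and the tropolone benzyl ether intact.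

Step 19
Reactants: 28 2-{(S)-[3,5-bis(benzyloxy)phenoxy][(2R)-oxiran-2-yl]methyl}-3,4,6-tris(benzyloxy)-8-(hydroxymethyl)-5H-benzo[7]annulen-5-one
Product: 29 2-{(S)-[3,5-bis(benzyloxy)phenoxy][(2R)-oxiran-2-yl]methyl}-3,4,6-tris(benzyloxy)-5-oxo-5H-benzo[7]annulene-8-carbaldehyde
Conditions: Dess–Martin periodinane, NaHCO3, CH2Cl2, rt
Reagents that add atoms: none
Why: Dess–Martin oxidation converts the primary alcohol on the tropone ring into the aldehyde under non-acidic conditions that the epoxide tolerates.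

Step 20
Reactants: 29 2-{(S)-[3,5-bis(benzyloxy)phenoxy][(2R)-oxiran-2-yl]methyl}-3,4,6-tris(benzyloxy)-5-oxo-5H-benzo[7]annulene-8-carbaldehyde; 22 vinylmagnesium bromide
Product: 30 2-{(S)-[3,5-bis(benzyloxy)phenoxy][(2R)-oxiran-2-yl]methyl}-3,4,6-tris(benzyloxy)-8-(1-hydroxyprop-2-en-1-yl)-5H-benzo[7]annulen-5-one (both carbinol epimers)
Conditions: 22 (1.2 equiv), THF, −78 °C; aq. NH4Cl
Reagents that add atoms: none
Why: Grignard 1,2-addition to the electrophilic tropone-bound aldehyde at −78 °C outpaces opening of the terminal epoxide and attack on the tropone, and it gives both carbinol epimers for resolution in step 21.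

Step 21
Reactants: 30 2-{(S)-[3,5-bis(benzyloxy)phenoxy][(2R)-oxiran-2-yl]methyl}-3,4,6-tris(benzyloxy)-8-(1-hydroxyprop-2-en-1-yl)-5H-benzo[7]annulen-5-one
Product: 31 2-{(S)-[3,5-bis(benzyloxy)phenoxy][(2R)-oxiran-2-yl]methyl}-3,4,6-tris(benzyloxy)-8-{(S)-hydroxy[(2R)-oxiran-2-yl]methyl}-5H-benzo[7]annulen-5-one
Conditions: Ti(OiPr)4 (30 mol %), L-(+)-DIPT (36 mol %), t-BuOOH (0.55 equiv), 4 Å MS, CH2Cl2, −20 °C
Reagents that add atoms: tert-butyl hydroperoxide CC(C)(C)OO
Why: Sharpless kinetic resolution with the same L-(+)-tartrate epoxidises only the epimer with the fast-reacting carbinol configuration to the erythro epoxy alcohol with (S)-carbinol and (R)-oxirane centres (the latter is C3 of unit G), while the other epimer stays as allylic alcohol and is separated.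

Step 22
Reactants: 31 2-{(S)-[3,5-bis(benzyloxy)phenoxy][(2R)-oxiran-2-yl]methyl}-3,4,6-tris(benzyloxy)-8-{(S)-hydroxy[(2R)-oxiran-2-yl]methyl}-5H-benzo[7]annulen-5-one; 32 3,5-bis(benzyloxy)phenol
Product: 33 2-{(S)-[3,5-bis(benzyloxy)phenoxy][(2R)-oxiran-2-yl]methyl}-8-{(R)-[3,5-bis(benzyloxy)phenoxy][(2R)-oxiran-2-yl]methyl}-3,4,6-tris(benzyloxy)-5H-benzo[7]annulen-5-one
Conditions: 32, PPh3, DIAD, toluene, 0 °C → rt
Reagents that add atoms: none
Why: Mitsunobu etherification, in which the phenoxide displaces the oxyphosphonium group in an SN2 reaction with inversion (S to R, C2 of unit G), ionisation being disfavoured because the carbinol sits on the electron-poor tropone ring.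

Step 23
Reactants: 33 2-{(S)-[3,5-bis(benzyloxy)phenoxy][(2R)-oxiran-2-yl]methyl}-8-{(R)-[3,5-bis(benzyloxy)phenoxy][(2R)-oxiran-2-yl]methyl}-3,4,6-tris(benzyloxy)-5H-benzo[7]annulen-5-one
Product: 34 3,4,6-tris(benzyloxy)-2-[(2S,3R)-5,7-bis(benzyloxy)-3-hydroxychroman-2-yl]-8-[(2R,3R)-5,7-bis(benzyloxy)-3-hydroxychroman-2-yl]-5H-benzo[7]annulen-5-one
Conditions: AuCl3 (10 mol %), AgOTf (30 mol %), 4 Å MS, ClCH2CH2Cl, rt
Reagents that add atoms: none
Why: AgOTf abstracts chloride from AuCl3 to give a cationic trivalent gold Lewis acid that binds each epoxide oxygen and polarises the terminal C4–O bond, after which the ortho carbon of the neighbouring 3,5-bis(benzyloxy)phenyl ether attacks C4 and the arenium ion rearomatises by proton loss (intramolecular Friedel–Crafts alkylation). The closest known reaction type is the gold-catalysed cyclisation of aryl glycidyl ethers to chroman-3-ols, including 2-aryl cases that lead to benzyl-protected flavan-3-ols. Ring C of unit F and ring C of unit G both close in the 6-endo-tet mode, with both epoxide carbons ending up inside the new pyran ring. No stereocentre is created, because the C3–O bonds are never broken and the C2 centres are spectators, so the (2S,3R) arm gives the trans ring and the (2R,3R) arm the cis ring. The step needs attack at the terminal carbon and not at the internal one (five-membered ring) and no ionisation of the benzylic C2–O aryl ethers, which is secured by the unhindered primary carbon, the inductive deactivation of C3 by the adjacent C2–O bond, the electron-poor tropone ring on arm G and the acyl-bearing para position on arm F. Because the two ortho positions of each symmetric aryl ether are equivalent, no regiochemical choice arises on the arene.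

Step 24
Reactants: 34 3,4,6-tris(benzyloxy)-2-[(2S,3R)-5,7-bis(benzyloxy)-3-hydroxychroman-2-yl]-8-[(2R,3R)-5,7-bis(benzyloxy)-3-hydroxychroman-2-yl]-5H-benzo[7]annulen-5-one
Product: 35 3,4,6-tris(benzyloxy)-2-{(2S,3R)-5,7-bis(benzyloxy)-3-[(tert-butyldimethylsilyl)oxy]chroman-2-yl}-8-[(2R,3R)-5,7-bis(benzyloxy)-3-hydroxychroman-2-yl]-5H-benzo[7]annulen-5-one
Conditions: TBSCl (1.1 equiv), imidazole, DMF, 0 °C
Reagents that add atoms: tert-butyl(chloro)dimethylsilane CC(C)(C)[Si](C)(C)Cl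
Why: Sterically controlled silylation is expected to take the equatorial C3 hydroxyl of the trans unit F in preference to the axial C3 hydroxyl of the cis unit G.

Step 25
Reactants: 35 3,4,6-tris(benzyloxy)-2-{(2S,3R)-5,7-bis(benzyloxy)-3-[(tert-butyldimethylsilyl)oxy]chroman-2-yl}-8-[(2R,3R)-5,7-bis(benzyloxy)-3-hydroxychroman-2-yl]-5H-benzo[7]annulen-5-one; 36 3,4,5-tris(benzyloxy)benzoic acid
Product: 38 (2R,3R)-5,7-bis(benzyloxy)-2-[3,4,6-tris(benzyloxy)-2-{(2S,3R)-5,7-bis(benzyloxy)-3-[(tert-butyldimethylsilyl)oxy]chroman-2-yl}-5-oxo-5H-benzo[7]annulen-8-yl]chroman-3-yl 3,4,5-tris(benzyloxy)benzoate, via galloyl chloride 37 (not isolated)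
Conditions: 36, (COCl)2, DMF (cat.), CH2Cl2, 0 °C → rt; then 35, Et3N, DMAP, CH2Cl2, rt
Reagents that add atoms: none
Why: DMAP-catalysed acylation (esterification via the acid chloride 37) of the remaining axial alcohol forms the ester at oxygen, so C3 of unit G keeps its configuration.

Step 26
Reactants: 38 (2R,3R)-5,7-bis(benzyloxy)-2-[3,4,6-tris(benzyloxy)-2-{(2S,3R)-5,7-bis(benzyloxy)-3-[(tert-butyldimethylsilyl)oxy]chroman-2-yl}-5-oxo-5H-benzo[7]annulen-8-yl]chroman-3-yl 3,4,5-tris(benzyloxy)benzoate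
Product: 39 (2R,3R)-5,7-dihydroxy-2-{3,4,6-trihydroxy-5-oxo-2-[(2S,3R)-3,5,7-trihydroxychroman-2-yl]-5H-benzo[7]annulen-8-yl}chroman-3-yl 3,4,5-trihydroxybenzoate (CNP0259919.1)
Conditions: H2 (1 atm), Pd(OH)2/C, HCl (cat.), THF/MeOH, rt
Reagents that add atoms: none
Why: Palladium-catalysed hydrogenolysis removes the ten benzyl ethers and the trace of HCl in methanol solvolyses the silyl ether in the same flask, conditions under which the gallate ester, the cyclic benzylic C2–O bonds and all four stereocentres are expected to persist.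

Compound list
1 | 5-bromo-2-hydroxy-3-methoxybenzaldehyde | COc1cc(Br)cc(C=O)c1O | starting material
2 | 2-(benzyloxy)-5-bromo-3-methoxybenzaldehyde | COc1cc(Br)cc(C=O)c1OCc1ccccc1 | intermediate
3 | 2-[2-(benzyloxy)-5-bromo-3-methoxyphenyl]-1,3-dioxolane | COc1cc(Br)cc(C2OCCO2)c1OCc1ccccc1 | intermediate
4 | [3-(benzyloxy)-6-bromo-4-(1,3-dioxolan-2-yl)-2-methoxyphenyl]lithium | COc1c([Li])c(Br)cc(C2OCCO2)c1OCc1ccccc1 | intermediate
5 | 3-(benzyloxy)-6-bromo-4-(1,3-dioxolan-2-yl)-2-methoxybenzoic acid | COc1c(C(=O)O)c(Br)cc(C2OCCO2)c1OCc1ccccc1 | intermediate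
6 | lithium 3-(benzyloxy)-4-(1,3-dioxolan-2-yl)-6-lithio-2-methoxybenzoate | COc1c(C(=O)O[Li])c([Li])cc(C2OCCO2)c1OCc1ccccc1 | intermediate
7 | dilithium 3-(benzyloxy)-4-(1,3-dioxolan-2-yl)-2-methoxy-6-(oxidomethyl)benzoate | COc1c(C(=O)O[Li])c(CO[Li])cc(C2OCCO2)c1OCc1ccccc1 | intermediate
8 | tert-butyldimethylsilyl 3-(benzyloxy)-6-{[(tert-butyldimethylsilyl)oxy]methyl}-4-(1,3-dioxolan-2-yl)-2-methoxybenzoate | COc1c(C(=O)O[Si](C)(C)C(C)(C)C)c(CO[Si](C)(C)C(C)(C)C)cc(C2OCCO2)c1OCc1ccccc1 | intermediate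
9 | 3-(benzyloxy)-6-{[(tert-butyldimethylsilyl)oxy]methyl}-4-(1,3-dioxolan-2-yl)-2-methoxybenzoic acid | COc1c(C(=O)O)c(CO[Si](C)(C)C(C)(C)C)cc(C2OCCO2)c1OCc1ccccc1 | intermediate
10 | 3-(benzyloxy)-6-{[(tert-butyldimethylsilyl)oxy]methyl}-4-(1,3-dioxolan-2-yl)-2-methoxybenzoyl chloride | COc1c(C(=O)Cl)c(CO[Si](C)(C)C(C)(C)C)cc(C2OCCO2)c1OCc1ccccc1 | intermediate
11 | 1-[3-(benzyloxy)-6-{[(tert-butyldimethylsilyl)oxy]methyl}-4-(1,3-dioxolan-2-yl)-2-methoxyphenyl]-2-diazoethan-1-one | COc1c(C(=O)C=[N+]=[N-])c(CO[Si](C)(C)C(C)(C)C)cc(C2OCCO2)c1OCc1ccccc1 | intermediate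
12 | 1-[3-(benzyloxy)-4-(1,3-dioxolan-2-yl)-6-(hydroxymethyl)-2-methoxyphenyl]-2-diazoethan-1-one | COc1c(C(=O)C=[N+]=[N-])c(CO)cc(C2OCCO2)c1OCc1ccccc1 | intermediate
13 | 4-(benzyloxy)-2-(diazoacetyl)-5-(1,3-dioxolan-2-yl)-3-methoxybenzaldehyde | COc1c(C(=O)C=[N+]=[N-])c(C=O)cc(C2OCCO2)c1OCc1ccccc1 | intermediate
14 | methyl propiolate | C#CC(=O)OC | starting material
15 | 6-(benzyloxy)-7-(1,3-dioxolan-2-yl)-5-methoxy-2-benzopyrylium-4-olate | COc1c(OCc2ccccc2)c(C2OCCO2)cc2c[o+]cc([O-])c12 | intermediate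
16 | methyl 3-(benzyloxy)-2-(1,3-dioxolan-2-yl)-4-methoxy-5-oxo-6,9-dihydro-5H-6,9-epoxybenzo[7]annulene-8-carboxylate (racemic, bridge necessarily cis) | COC(=O)C1=CC2OC1c1cc(C3OCCO3)c(OCc3ccccc3)c(OC)c1C2=O | intermediate
17 | [3-(benzyloxy)-2-(1,3-dioxolan-2-yl)-5-hydroxy-4-methoxy-6,9-dihydro-5H-6,9-epoxybenzo[7]annulen-8-yl]methanol (racemic, C5 epimers) | OCC1=CC2OC1c1cc(C3OCCO3)c(OCc3ccccc3)c(OC)c1C2O | intermediate
18 | 3-(benzyloxy)-8-{[(tert-butyldiphenylsilyl)oxy]methyl}-2-(1,3-dioxolan-2-yl)-4-methoxy-6,9-dihydro-5H-6,9-epoxybenzo[7]annulen-5-ol (racemic, C5 epimers) | CC(C)(C)[Si](c1ccccc1)(c1ccccc1)OCC1=CC2OC1c1cc(C3OCCO3)c(OCc3ccccc3)c(OC)c1C2O | intermediate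
19 | 3-(benzyloxy)-8-{[(tert-butyldiphenylsilyl)oxy]methyl}-2-(1,3-dioxolan-2-yl)-4-methoxy-6,9-dihydro-5H-6,9-epoxybenzo[7]annulen-5-one (racemic) | CC(C)(C)[Si](c1ccccc1)(c1ccccc1)OCC1=CC2OC1c1cc(C3OCCO3)c(OCc3ccccc3)c(OC)c1C2=O | intermediate
20 | 8-{[(tert-butyldiphenylsilyl)oxy]methyl}-3,4,6-trihydroxy-5-oxo-5H-benzo[7]annulene-2-carbaldehyde | O=Cc1cc2cc(CO[Si](c3ccccc3)(c3ccccc3)C(C)(C)C)cc(O)c(=O)c2c(O)c1O | intermediate
21 | 3,4,6-tris(benzyloxy)-8-{[(tert-butyldiphenylsilyl)oxy]methyl}-5-oxo-5H-benzo[7]annulene-2-carbaldehyde | O=Cc1cc2cc(CO[Si](c3ccccc3)(c3ccccc3)C(C)(C)C)cc(OCc3ccccc3)c(=O)c2c(OCc3ccccc3)c1OCc1ccccc1 | intermediate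
22 | vinylmagnesium bromide | C=C[Mg]Br | starting material
23 | 3,4,6-tris(benzyloxy)-8-{[(tert-butyldiphenylsilyl)oxy]methyl}-2-(1-hydroxyprop-2-en-1-yl)-5H-benzo[7]annulen-5-one (racemic) | C=CC(O)c1cc2cc(CO[Si](c3ccccc3)(c3ccccc3)C(C)(C)C)cc(OCc3ccccc3)c(=O)c2c(OCc3ccccc3)c1OCc1ccccc1 | intermediate
24 | 3,4,6-tris(benzyloxy)-8-{[(tert-butyldiphenylsilyl)oxy]methyl}-2-{(S)-hydroxy[(2R)-oxiran-2-yl]methyl}-5H-benzo[7]annulen-5-one | O[C@H]([C@H]1CO1)c1cc2cc(CO[Si](c3ccccc3)(c3ccccc3)C(C)(C)C)cc(OCc3ccccc3)c(=O)c2c(OCc3ccccc3)c1OCc1ccccc1 | intermediate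
25 | 3,5-bis(benzyloxy)phenylboronic acid | OB(O)c1cc(OCc2ccccc2)cc(OCc2ccccc2)c1 | starting material
26 | potassium [3,5-bis(benzyloxy)phenyl]trifluoroborate | [K+].F[B-](F)(F)c1cc(OCc2ccccc2)cc(OCc2ccccc2)c1 | intermediate
27 | 2-{(S)-[3,5-bis(benzyloxy)phenoxy][(2R)-oxiran-2-yl]methyl}-3,4,6-tris(benzyloxy)-8-{[(tert-butyldiphenylsilyl)oxy]methyl}-5H-benzo[7]annulen-5-one | C(Oc1cc(OCc2ccccc2)cc(O[C@H]([C@H]2CO2)c2cc3cc(CO[Si](c4ccccc4)(c4ccccc4)C(C)(C)C)cc(OCc4ccccc4)c(=O)c3c(OCc4ccccc4)c2OCc2ccccc2)c1)c1ccccc1 | intermediate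
28 | 2-{(S)-[3,5-bis(benzyloxy)phenoxy][(2R)-oxiran-2-yl]methyl}-3,4,6-tris(benzyloxy)-8-(hydroxymethyl)-5H-benzo[7]annulen-5-one | C(Oc1cc(OCc2ccccc2)cc(O[C@H]([C@H]2CO2)c2cc3cc(CO)cc(OCc4ccccc4)c(=O)c3c(OCc4ccccc4)c2OCc2ccccc2)c1)c1ccccc1 | intermediate
29 | 2-{(S)-[3,5-bis(benzyloxy)phenoxy][(2R)-oxiran-2-yl]methyl}-3,4,6-tris(benzyloxy)-5-oxo-5H-benzo[7]annulene-8-carbaldehyde | C(Oc1cc(OCc2ccccc2)cc(O[C@H]([C@H]2CO2)c2cc3cc(C=O)cc(OCc4ccccc4)c(=O)c3c(OCc4ccccc4)c2OCc2ccccc2)c1)c1ccccc1 | intermediate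
30 | 2-{(S)-[3,5-bis(benzyloxy)phenoxy][(2R)-oxiran-2-yl]methyl}-3,4,6-tris(benzyloxy)-8-(1-hydroxyprop-2-en-1-yl)-5H-benzo[7]annulen-5-one (both carbinol epimers) | C(Oc1cc(OCc2ccccc2)cc(O[C@H]([C@H]2CO2)c2cc3cc(C(O)C=C)cc(OCc4ccccc4)c(=O)c3c(OCc4ccccc4)c2OCc2ccccc2)c1)c1ccccc1 | intermediate
31 | 2-{(S)-[3,5-bis(benzyloxy)phenoxy][(2R)-oxiran-2-yl]methyl}-3,4,6-tris(benzyloxy)-8-{(S)-hydroxy[(2R)-oxiran-2-yl]methyl}-5H-benzo[7]annulen-5-one | C(Oc1cc(OCc2ccccc2)cc(O[C@H]([C@H]2CO2)c2cc3cc([C@H](O)[C@H]4CO4)cc(OCc4ccccc4)c(=O)c3c(OCc4ccccc4)c2OCc2ccccc2)c1)c1ccccc1 | intermediate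
32 | 3,5-bis(benzyloxy)phenol | Oc1cc(OCc2ccccc2)cc(OCc2ccccc2)c1 | starting material
33 | 2-{(S)-[3,5-bis(benzyloxy)phenoxy][(2R)-oxiran-2-yl]methyl}-8-{(R)-[3,5-bis(benzyloxy)phenoxy][(2R)-oxiran-2-yl]methyl}-3,4,6-tris(benzyloxy)-5H-benzo[7]annulen-5-one | C(Oc1cc(OCc2ccccc2)cc(O[C@H]([C@H]2CO2)c2cc3cc([C@@H](Oc4cc(OCc5ccccc5)cc(OCc5ccccc5)c4)[C@H]4CO4)cc(OCc4ccccc4)c(=O)c3c(OCc4ccccc4)c2OCc2ccccc2)c1)c1ccccc1 | intermediate
34 | 3,4,6-tris(benzyloxy)-2-[(2S,3R)-5,7-bis(benzyloxy)-3-hydroxychroman-2-yl]-8-[(2R,3R)-5,7-bis(benzyloxy)-3-hydroxychroman-2-yl]-5H-benzo[7]annulen-5-one | O[C@@H]1Cc2c(OCc3ccccc3)cc(OCc3ccccc3)cc2O[C@@H]1c1cc(OCc2ccccc2)c(=O)c2c(OCc3ccccc3)c(OCc3ccccc3)c([C@@H]3Oc4cc(OCc5ccccc5)cc(OCc5ccccc5)c4C[C@H]3O)cc2c1 | intermediate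
35 | 3,4,6-tris(benzyloxy)-2-{(2S,3R)-5,7-bis(benzyloxy)-3-[(tert-butyldimethylsilyl)oxy]chroman-2-yl}-8-[(2R,3R)-5,7-bis(benzyloxy)-3-hydroxychroman-2-yl]-5H-benzo[7]annulen-5-one | O[C@@H]1Cc2c(OCc3ccccc3)cc(OCc3ccccc3)cc2O[C@@H]1c1cc(OCc2ccccc2)c(=O)c2c(OCc3ccccc3)c(OCc3ccccc3)c([C@@H]3Oc4cc(OCc5ccccc5)cc(OCc5ccccc5)c4C[C@H]3O[Si](C)(C)C(C)(C)C)cc2c1 | intermediate
36 | 3,4,5-tris(benzyloxy)benzoic acid | OC(=O)c1cc(OCc2ccccc2)c(OCc2ccccc2)c(OCc2ccccc2)c1 | starting material
37 | 3,4,5-tris(benzyloxy)benzoyl chloride | ClC(=O)c1cc(OCc2ccccc2)c(OCc2ccccc2)c(OCc2ccccc2)c1 | intermediate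
38 | (2R,3R)-5,7-bis(benzyloxy)-2-[3,4,6-tris(benzyloxy)-2-{(2S,3R)-5,7-bis(benzyloxy)-3-[(tert-butyldimethylsilyl)oxy]chroman-2-yl}-5-oxo-5H-benzo[7]annulen-8-yl]chroman-3-yl 3,4,5-tris(benzyloxy)benzoate | O=C(O[C@@H]1Cc2c(OCc3ccccc3)cc(OCc3ccccc3)cc2O[C@@H]1c1cc(OCc2ccccc2)c(=O)c2c(OCc3ccccc3)c(OCc3ccccc3)c([C@@H]3Oc4cc(OCc5ccccc5)cc(OCc5ccccc5)c4C[C@H]3O[Si](C)(C)C(C)(C)C)cc2c1)c1cc(OCc2ccccc2)c(OCc2ccccc2)c(OCc2ccccc2)c1 | intermediate
39 | (2R,3R)-5,7-dihydroxy-2-{3,4,6-trihydroxy-5-oxo-2-[(2S,3R)-3,5,7-trihydroxychroman-2-yl]-5H-benzo[7]annulen-8-yl}chroman-3-yl 3,4,5-trihydroxybenzoate (CNP0259919.1) | O=C(O[C@@H]1Cc2c(O)cc(O)cc2O[C@@H]1c1cc(O)c(=O)c2c(O)c(O)c([C@@H]3Oc4cc(O)cc(O)c4C[C@H]3O)cc2c1)c1cc(O)c(O)c(O)c1 | target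

Total step count: 26.
Longest linear sequence: 25 steps (steps 1–15 and 17–26, from 1 to 39); step 16 is a one-step side branch.

Steps most likely to fail

Step 23. The double closure may stop after one ring or open an epoxide at the internal carbon to a five-membered ring. The triflate-containing medium may also detach the benzyl group from the tropolone oxygen and transfer it to ring A. The fallback sets out from 33 and replaces metal Lewis-acid catalysis by hydrogen-bond activation. Compound 33 is dissolved in (CF3)2CHOH and warmed to 40 °C without any metal or added acid, so that the fluorinated alcohol activates both epoxides and stabilises the arenium intermediates. The sequence comes back to the route at 34 and makes no compound outside the list (F0).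

Step 24. The silylation may fail to discriminate between the two secondary alcohols, giving poor site selectivity. The fallback sets out from 34 and drops the protecting group. Compound 34 is acylated with a slight deficiency of 37 (Et3N, DMAP, CH2Cl2, −20 °C) and the monoesters are separated by chromatography to give (2R,3R)-5,7-bis(benzyloxy)-2-{3,4,6-tris(benzyloxy)-2-[(2S,3R)-5,7-bis(benzyloxy)-3-hydroxychroman-2-yl]-5-oxo-5H-benzo[7]annulen-8-yl}chroman-3-yl 3,4,5-tris(benzyloxy)benzoate F3. Unreacted 34 is returned to the pool, as is the wrong isomer after methanolysis. Hydrogenolysis of F3 (H2, Pd(OH)2/C, THF/MeOH) rejoins the route at 39.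

Step 17. The oxidative coupling may be slow on the hindered secondary carbinol, and acetate or DMAP may open the epoxide, so that the epoxy alcohol is lost. The fallback reaches net retention by double inversion with known chemistry and sets out from 24. Mitsunobu esterification with 4-nitrobenzoic acid (PPh3, DIAD, toluene) gives the inverted ester (R)-[3,4,6-tris(benzyloxy)-8-{[(tert-butyldiphenylsilyl)oxy]methyl}-5-oxo-5H-benzo[7]annulen-2-yl][(2R)-oxiran-2-yl]methyl 4-nitrobenzoate F1. Brief methanolysis (K2CO3, MeOH, 0 °C) gives the threo alcohol 3,4,6-tris(benzyloxy)-8-{[(tert-butyldiphenylsilyl)oxy]methyl}-2-{(R)-hydroxy[(2R)-oxiran-2-yl]methyl}-5H-benzo[7]annulen-5-one F2. A second Mitsunobu reaction with 32 inverts the carbinol again and comes back to the route at 27.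

Further compounds
F1 | step 17 | (R)-[3,4,6-tris(benzyloxy)-8-{[(tert-butyldiphenylsilyl)oxy]methyl}-5-oxo-5H-benzo[7]annulen-2-yl][(2R)-oxiran-2-yl]methyl 4-nitrobenzoate | O=C(O[C@@H]([C@H]1CO1)c1cc2cc(CO[Si](c3ccccc3)(c3ccccc3)C(C)(C)C)cc(OCc3ccccc3)c(=O)c2c(OCc3ccccc3)c1OCc1ccccc1)c1ccc(cc1)[N+](=O)[O-]
F2 | step 17 | 3,4,6-tris(benzyloxy)-8-{[(tert-butyldiphenylsilyl)oxy]methyl}-2-{(R)-hydroxy[(2R)-oxiran-2-yl]methyl}-5H-benzo[7]annulen-5-one | O[C@@H]([C@H]1CO1)c1cc2cc(CO[Si](c3ccccc3)(c3ccccc3)C(C)(C)C)cc(OCc3ccccc3)c(=O)c2c(OCc3ccccc3)c1OCc1ccccc1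
F0 | step 23 | none | none
F3 | step 24 | (2R,3R)-5,7-bis(benzyloxy)-2-{3,4,6-tris(benzyloxy)-2-[(2S,3R)-5,7-bis(benzyloxy)-3-hydroxychroman-2-yl]-5-oxo-5H-benzo[7]annulen-8-yl}chroman-3-yl 3,4,5-tris(benzyloxy)benzoate | O=C(O[C@@H]1Cc2c(OCc3ccccc3)cc(OCc3ccccc3)cc2O[C@@H]1c1cc(OCc2ccccc2)c(=O)c2c(OCc3ccccc3)c(OCc3ccccc3)c([C@@H]3Oc4cc(OCc5ccccc5)cc(OCc5ccccc5)c4C[C@H]3O)cc2c1)c1cc(OCc2ccccc2)c(OCc2ccccc2)c(OCc2ccccc2)c1
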